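**Assumption:** Mururin C as drawn has no stereocentre or stereogenic axis, so "single enantiomer" does not apply; the route targets the achiral structure exactly as given in the SMILES.

## Retrosynthetic overview

1. Mururin C ⇐ one acidic global unmasking (dimethyl acetal → CHO, two MOM ethers, one TBS ether) of the 3-(dimethoxymethyl)benzofuran 9.
2. The furan ring (O1–C2) and the C3–formyl carbon bond are formed together by a new Pt(II)-catalysed migratory "oxy-formylation" of the o-alkynylaryl dimethyl orthoformate 8.
3. 8 ⇐ Sonogashira coupling of the iodoaryl orthoformate 4 with the arylacetylene 7.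
4. 4 ⇐ dihydroconiferyl alcohol 1 (ortho-iodination, TBS protection, O-dimethoxymethylation); 7 ⇐ 5-hydroxyvanillin 5 (bis-MOM protection, Ohira–Bestmann alkynylation).
5. Ring order: both benzene rings are purchased; the furan is the only ring built, in step 7.

## Route

**Step 1**
Reactants: 1, 3-(4-hydroxy-3-methoxyphenyl)propan-1-ol (dihydroconiferyl alcohol)
Product: 2, 4-(3-hydroxypropyl)-2-iodo-6-methoxyphenol
Conditions: I2 (1.05 eq), KI, NaHCO3, THF/H2O, 0 °C → rt
Reagents that add atoms: iodine, II
Why: Phenoxide-directed electrophilic aromatic iodination; the para position is blocked and only one position ortho to OH is free, so iodine enters there rather than para to OMe.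

**Step 2**
Reactants: 2, 4-(3-hydroxypropyl)-2-iodo-6-methoxyphenol
Product: 3, 4-[3-(tert-butyldimethylsilyloxy)propyl]-2-iodo-6-methoxyphenol
Conditions: TBSCl (2.3 eq), imidazole, DMF, rt; then K2CO3, MeOH, rt (one pot)
Reagents that add atoms: tert-butyldimethylsilyl chloride, CC(C)(C)[Si](C)(C)Cl
Why: Exhaustive silylation followed by selective methanolysis of the much more labile aryl silyl ether leaves only the primary alkyl TBS ether (standard silyl protection/selective desilylation).

**Step 3**
Reactants: 3, 4-[3-(tert-butyldimethylsilyloxy)propyl]-2-iodo-6-methoxyphenol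
Product: 4, tert-butyl{3-[4-(dimethoxymethoxy)-3-iodo-5-methoxyphenyl]propoxy}dimethylsilane (the aryl dimethyl orthoformate, ArO–CH(OMe)2)
Conditions: NaH, THF, 0 °C; then [HC(OMe)2]BF4 (pre-formed from HC(OMe)3/BF3·OEt2, CH2Cl2, −30 °C), −78 → 0 °C; Et3N quench, filtration through basic alumina
Reagents that add atoms: dimethoxycarbenium tetrafluoroborate, CO[CH+]OC.F[B-](F)(F)F
Why: O-alkylation of a hard phenoxide by a dialkoxycarbenium salt is the classical mixed-orthoester synthesis (Meerwein-type); the product is base-stable and is kept away from acid.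

**Step 4**
Reactants: 5, 3,4-dihydroxy-5-methoxybenzaldehyde (5-hydroxyvanillin)
Product: 6, 3-methoxy-4,5-bis(methoxymethoxy)benzaldehyde
Conditions: MOMCl (2.6 eq), iPr2NEt, CH2Cl2, 0 °C → rt
Reagents that add atoms: chloromethyl methyl ether, COCCl
Why: Standard Williamson-type acetal protection of both catechol hydroxyls; the aldehyde is inert.

**Step 5**
Reactants: 6, 3-methoxy-4,5-bis(methoxymethoxy)benzaldehyde
Product: 7, 5-ethynyl-1-methoxy-2,3-bis(methoxymethoxy)benzene
Conditions: dimethyl (1-diazo-2-oxopropyl)phosphonate, K2CO3, MeOH, rt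
Reagents that add atoms: Ohira–Bestmann reagent, CC(=O)C(=[N+]=[N-])P(=O)(OC)OC (delivers the terminal alkyne carbon)
Why: Seyferth–Gilbert homologation (Ohira–Bestmann variant) converts the aryl aldehyde into the terminal alkyne under mild base that MOM ethers tolerate.

**Step 6**
Reactants: 4, tert-butyl{3-[4-(dimethoxymethoxy)-3-iodo-5-methoxyphenyl]propoxy}dimethylsilane; 7, 5-ethynyl-1-methoxy-2,3-bis(methoxymethoxy)benzene
Product: 8, tert-butyl{3-[4-(dimethoxymethoxy)-3-methoxy-5-{[3-methoxy-4,5-bis(methoxymethoxy)phenyl]ethynyl}phenyl]propoxy}dimethylsilane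
Conditions: PdCl2(PPh3)2 (3 mol %), CuI (5 mol %), Et3N/THF, degassed, rt → 40 °C; NaHCO3 work-up, Et3N-deactivated silica
Reagents that add atoms: none
Why: Sonogashira coupling of an aryl iodide; the amine medium preserves the orthoester, and because the phenol oxygen is already capped no premature cyclisation to a 3-H benzofuran can occur.

**Step 7**
Reactants: 8, the o-alkynylaryl dimethyl orthoformate from step 6
Product: 9, tert-butyl{3-[3-(dimethoxymethyl)-7-methoxy-2-[3-methoxy-4,5-bis(methoxymethoxy)phenyl]-1-benzofuran-5-yl]propoxy}dimethylsilane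
Conditions: PtCl2 (5 mol %), 1,5-cyclooctadiene (20 mol %), 2,6-di-tert-butylpyridine (10 mol %), 4 Å MS, toluene, 40 °C
Reagents that add atoms: none (isomerisation)
Why: Proposed new method: Pt(II) π-activates the diarylalkyne, the aryl ether oxygen adds anti in a 5-endo-dig sense at the alkyne carbon bearing the electron-rich aryl group to give a 3-platinated O-(dimethoxymethyl)benzofuranium ion, the O–CH(OMe)2 bond then ionises easily because it releases the doubly oxygen-stabilised dimethoxycarbenium ion, and this cation is captured within the ion pair by the nucleophilic C3–Pt bond, forming C3–CH(OMe)2 and releasing Pt(II) with no proton available for protodemetalation (net addition of an orthoester C–O bond across the alkyne, i.e. oxy-formylation); the closest known reaction type is the Pt(II)/Au(I)-catalysed carboalkoxylation of o-alkynylphenyl acetals and ethers (1,3-shift of α-alkoxyalkyl, allyl or benzyl groups) to 2,3-disubstituted benzofurans, which has not been shown for an orthoformate as a masked formyl group.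

**Step 8**
Reactants: 9, the 3-(dimethoxymethyl)benzofuran from step 7
Product: 10, Mururin C, 2-(3,4-dihydroxy-5-methoxyphenyl)-5-(3-hydroxypropyl)-7-methoxy-1-benzofuran-3-carbaldehyde
Conditions: 3 M aq. HCl, THF/MeOH (2:1), 45 °C, Ar
Reagents that add atoms: water, O (the aldehyde oxygen)
Why: Acid hydrolysis cleaves the dimethyl acetal, both aryl MOM acetals and the primary TBS ether in one operation, while the aryl methyl ethers, the benzofuran and the vinylogous-ester-type aldehyde are stable to aqueous HCl.

## Compound list

1 | 3-(4-hydroxy-3-methoxyphenyl)propan-1-ol (dihydroconiferyl alcohol) | OCCCc1ccc(O)c(OC)c1 | starting material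
2 | 4-(3-hydroxypropyl)-2-iodo-6-methoxyphenol | OCCCc1cc(I)c(O)c(OC)c1 | intermediate
3 | 4-[3-(tert-butyldimethylsilyloxy)propyl]-2-iodo-6-methoxyphenol | CC(C)(C)[Si](C)(C)OCCCc1cc(I)c(O)c(OC)c1 | intermediate
4 | tert-butyl{3-[4-(dimethoxymethoxy)-3-iodo-5-methoxyphenyl]propoxy}dimethylsilane | CC(C)(C)[Si](C)(C)OCCCc1cc(I)c(OC(OC)OC)c(OC)c1 | intermediate
5 | 3,4-dihydroxy-5-methoxybenzaldehyde (5-hydroxyvanillin) | O=Cc1cc(O)c(O)c(OC)c1 | starting material
6 | 3-methoxy-4,5-bis(methoxymethoxy)benzaldehyde | O=Cc1cc(OC)c(OCOC)c(OCOC)c1 | intermediate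
7 | 5-ethynyl-1-methoxy-2,3-bis(methoxymethoxy)benzene | C#Cc1cc(OC)c(OCOC)c(OCOC)c1 | intermediate
8 | tert-butyl{3-[4-(dimethoxymethoxy)-3-methoxy-5-{[3-methoxy-4,5-bis(methoxymethoxy)phenyl]ethynyl}phenyl]propoxy}dimethylsilane | CC(C)(C)[Si](C)(C)OCCCc1cc(OC)c(OC(OC)OC)c(C#Cc2cc(OC)c(OCOC)c(OCOC)c2)c1 | intermediate
9 | tert-butyl{3-[3-(dimethoxymethyl)-7-methoxy-2-[3-methoxy-4,5-bis(methoxymethoxy)phenyl]-1-benzofuran-5-yl]propoxy}dimethylsilane | CC(C)(C)[Si](C)(C)OCCCc1cc(OC)c2oc(-c3cc(OC)c(OCOC)c(OCOC)c3)c(C(OC)OC)c2c1 | intermediate
10 | Mururin C, 2-(3,4-dihydroxy-5-methoxyphenyl)-5-(3-hydroxypropyl)-7-methoxy-1-benzofuran-3-carbaldehyde (achiral) | COc1cc(-c2oc3c(OC)cc(CCCO)cc3c2C=O)cc(O)c1O | target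

## Summary

Total steps: 8.
Longest linear sequence: 6 (steps 1, 2, 3, 6, 7, 8); the alkyne arm is 2 steps (4, 5).

Three steps most likely to fail:

1. **Step 7 (proposed new Pt-catalysed oxy-formylation).** Risk: loss of the dimethoxymethyl group and protodemetalation to the 3-H benzofuran, or poor turnover. Fallback (known chemistry): drop the orthoformate; couple the free iodophenol 3 with alkyne 7 under Sonogashira conditions at 60–80 °C so that Cu/base-mediated 5-endo-dig cyclisation gives the 2-aryl-3-H-benzofuran, install the aldehyde by Vilsmeier–Haack formylation (POCl3/DMF) at C3 with the side-chain alcohol carried as an acetate, then deprotect. Any 3-H benzofuran formed in step 7 can be sent through the same formylation.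

2. **Step 3 (mixed aryl dimethyl orthoformate formation and handling).** Risk: hydrolysis on isolation, ring C-alkylation, or TBS loss from adventitious acid. Fallback: replace the orthoformate carrier with a simple MOM ether on 3 (MOMCl, iPr2NEt), carry out the known Pt(II)-catalysed 1,3-shift of the methoxymethyl group to give the 3-(methoxymethyl)benzofuran, and oxidise that benzylic ether to the aldehyde with DDQ/H2O.

3. **Step 8 (global acid deprotection).** Risk: formaldehyde released from the MOM groups alkylating the electron-rich catechol ring, or catechol oxidation. Fallback: protect the catechol of 5 as a bis-benzyl ether instead (BnBr, K2CO3) and finish in two stages: mild aqueous acid to remove TBS and the acetal, then BCl3/pentamethylbenzene at −78 °C for non-hydrolytic debenzylation, which spares the aldehyde and methyl ethers.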